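Ring B of the target (labdane numbering) carries oxygen at C6 and C9, para to each other, methyl groups at C8 and C10, and is cis-fused to ring A (C5–H and C10–CH3 on one face): the retron of a quinone Diels–Alder adduct. A catalytic enantioselective [4+2] cycloaddition of 2,6-dimethyl-1,4-benzoquinone with 4-methylpenta-1,3-diene builds ring A in one operation: the diene terminus C1 bonds to C10 and the gem-dimethyl carbon C4 closes the ring onto C5, fixing both ring-fusion centres and delivering C6 and C9 as distinguishable carbonyls. The spiro ether–lactone is then grafted onto C9 with an enantiopure C11–C16 alkyne.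

Key step: step 1

Remark on numbering: C1–C5 and C10 form ring A, C5–C10 ring B; C11, C12, C13 and the ether oxygen complete the tetrahydrofuran; C14, C15 (OCH2) and C16 (C=O) the lactone. "Syn" and "anti" refer to the face of ring B that carries the C10 methyl group.

Assumption: the (S)-oxazaborolidinium ion of step 1 is taken to give the configuration drawn; it is available as either enantiomer, so the antipode would be used if the sense of induction proved opposite. The amino alcohol of step 6, also available as either enantiomer, is used as the one that delivers the drawn configuration.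

Step 1
Reactants: 1 2,6-dimethyl-1,4-benzoquinone; 2 4-methylpenta-1,3-diene
Product: 3 (4aS,8aR)-2,5,5,8a-tetramethyl-4a,5,8,8a-tetrahydronaphthalene-1,4-dione
Conditions: (S)-3,3-diphenyl-1-(2-methylphenyl)tetrahydro-1H,3H-pyrrolo[1,2-c][1,3,2]oxazaborole protonated with HN(SO2CF3)2 (20 mol %), 2 (5 equiv), CH2Cl2, −78 → −20 °C
Reagents that add atoms: none
Why: The cationic oxazaborolidinium ion binds the C6 carbonyl oxygen of 1 (unflanked, the more basic one, with an adjacent C–H for the usual secondary contact), so that C10, the methyl-bearing β-carbon, becomes the most electrophilic site; the unsubstituted terminus C1 of 2 bonds there in advance and ring A is completed when the gem-dimethyl terminus C4 bonds to C5 in a concerted but strongly asynchronous [4+2] cycloaddition. The closest known reaction type is the oxazaborolidinium-catalysed Diels–Alder reaction of methyl-substituted 1,4-benzoquinones with simple dienes, together with the Lewis-acid-reversed regiochemistry known for 1 and piperylene under BF3·OEt2. Ring A closes in the six-membered cycloaddition mode, suprafacial on both partners, with C1–C10 and C4–C5 as the two new ring bonds. C5 and C10 arise in the same suprafacial event, so C5–H and C10–CH3 are necessarily cis, and their absolute configuration (5S,10R) is dictated by the catalyst, which screens one face of the coordinated C5=C10 bond. The step needs regiocontrol (C4 to C5, not to C10), secured by the Lewis-acid polarisation and by the impossibility of joining the quaternary carbons C4 and C10, and face control, which is the task of the catalyst because the two ring double bonds of 1 are homotopic. The known reluctance of a diene with a cis-methyl group at its terminus is the accepted risk.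

Step 2
Reactants: 3 (4aS,8aR)-2,5,5,8a-tetramethyl-4a,5,8,8a-tetrahydronaphthalene-1,4-dione
Product: 4 (4R,4aS,8aR)-4-hydroxy-2,5,5,8a-tetramethyl-4a,5,8,8a-tetrahydronaphthalen-1(4H)-one
Conditions: NaBH4, CeCl3·7H2O, MeOH, −78 °C
Reagents that add atoms: none
Why: Luche 1,2-reduction should take the C6 carbonyl, which is not flanked by the C8 and C10 methyl groups, with hydride arriving on the convex (syn) face of the cis-fused bicycle, so that the new hydroxyl lies anti, cis to C4 (6R).

Step 3
Reactants: 4 (4R,4aS,8aR)-4-hydroxy-2,5,5,8a-tetramethyl-4a,5,8,8a-tetrahydronaphthalen-1(4H)-one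
Product: 5 (2R,4R,4aS,8aR)-4-hydroxy-2,5,5,8a-tetramethyloctahydronaphthalen-1(2H)-one
Conditions: H2 (1 atm), [Ir(cod)(PCy3)(py)]PF6 (5 mol %), CH2Cl2, rt
Reagents that add atoms: none
Why: Hydroxyl-directed homogeneous hydrogenation should deliver H2 to C7=C8 from the face of the C6 hydroxyl, which puts C8–H anti and the C8 methyl syn (8R), while the ring A double bond is saturated in the same operation.

Step 4
Reactants: 6 ethyl 1,3-dithiane-2-carboxylate; 7 (2-bromoethoxy)(tert-butyl)dimethylsilane
Product: 8 ethyl 2-[2-[(tert-butyldimethylsilyl)oxy]ethyl]-1,3-dithiane-2-carboxylate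
Conditions: NaH, DMF/toluene, 0 °C → rt
Reagents that add atoms: none
Why: Alkylation of the stabilised dithiane carboxylate anion, a masked glyoxylate anion (Corey–Seebach umpolung), with a primary bromide.

Step 5
Reactants: 8 ethyl 2-[2-[(tert-butyldimethylsilyl)oxy]ethyl]-1,3-dithiane-2-carboxylate
Product: 9 ethyl 4-[(tert-butyldimethylsilyl)oxy]-2-oxobutanoate
Conditions: N-bromosuccinimide, 2,6-lutidine, acetone/H2O, −10 °C
Reagents that add atoms: water, O
Why: Oxidative hydrolysis of the dithioketal unmasks the α-keto ester, and the lutidine buffers the HBr so that the silyl ether should survive.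

Step 6
Reactants: 9 ethyl 4-[(tert-butyldimethylsilyl)oxy]-2-oxobutanoate; 10 ethynyltrimethylsilane
Product: 12 ethyl (2S)-4-[(tert-butyldimethylsilyl)oxy]-2-ethynyl-2-hydroxybutanoate, via C-silylated carbinol 11 (not isolated)
Conditions: Zn(OTf)2 (20 mol %), threo-2-(dimethylamino)-1-(4-nitrophenyl)-3-(tert-butyldimethylsilyloxy)propan-1-ol (22 mol %, the enantiomer chosen for the required (S)-carbinol), Et3N, toluene, 70 °C; then K2CO3, EtOH, rt
Reagents that add atoms: none
Why: Catalytic asymmetric alkynylation of an α-keto ester, in which a zinc acetylide adds to the activated ketone within a chiral zinc amino-alkoxide complex that sets the tertiary carbinol (S), followed by mild ethanolysis of the C–Si bond in the same flask.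

Step 7
Reactants: 5 (2R,4R,4aS,8aR)-4-hydroxy-2,5,5,8a-tetramethyloctahydronaphthalen-1(2H)-one; 12 ethyl (2S)-4-[(tert-butyldimethylsilyl)oxy]-2-ethynyl-2-hydroxybutanoate
Product: 15 ethyl (2S)-4-[(tert-butyldimethylsilyl)oxy]-2-{[(1S,2R,4R,4aS,8aR)-1,4-dihydroxy-2,5,5,8a-tetramethyldecahydronaphthalen-1-yl]ethynyl}-2-hydroxybutanoate, via dilithio alkynyl alkoxide 13 (not isolated), via lithium alkoxide 14 (not isolated)
Conditions: 12 (1.5 equiv), LiN(i-Pr)2 (3.0 equiv), THF, −78 °C; 5, LiN(SiMe3)2 (1.0 equiv), THF, −78 °C; combine, −78 → 0 °C; aq. NH4Cl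
Reagents that add atoms: none
Why: 1,2-Addition of a slim lithium acetylide to a hindered 2,2,6-trisubstituted cyclohexanone should proceed by axial attack on the syn face; the C9 configuration so formed is of no consequence because C9 is re-formed in step 10, and the α-quaternary ester next to a lithium alkoxide should not be attacked at low temperature.

Step 8
Reactants: 15 ethyl (2S)-4-[(tert-butyldimethylsilyl)oxy]-2-{[(1S,2R,4R,4aS,8aR)-1,4-dihydroxy-2,5,5,8a-tetramethyldecahydronaphthalen-1-yl]ethynyl}-2-hydroxybutanoate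
Product: 16 ethyl (2S)-4-[(tert-butyldimethylsilyl)oxy]-2-hydroxy-2-{[(1S,2R,4aS,8aR)-1-hydroxy-2,5,5,8a-tetramethyl-4-oxodecahydronaphthalen-1-yl]ethynyl}butanoate
Conditions: Dess–Martin periodinane, CH2Cl2, 0 °C → rt
Reagents that add atoms: none
Why: Dess–Martin oxidation takes the only secondary alcohol (C6) and leaves the two tertiary carbinols, the alkyne and the silyl ether untouched; the ketone removes the C6 hydroxyl as a competing nucleophile for step 10 and prepares the later correction of C6.

Step 9
Reactants: 16 ethyl (2S)-4-[(tert-butyldimethylsilyl)oxy]-2-hydroxy-2-{[(1S,2R,4aS,8aR)-1-hydroxy-2,5,5,8a-tetramethyl-4-oxodecahydronaphthalen-1-yl]ethynyl}butanoate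
Product: 17 ethyl (2S)-4-[(tert-butyldimethylsilyl)oxy]-2-hydroxy-2-{(Z)-2-[(1R,2R,4aS,8aR)-1-hydroxy-2,5,5,8a-tetramethyl-4-oxodecahydronaphthalen-1-yl]ethenyl}butanoate
Conditions: H2 (1 atm), Pd/CaCO3 poisoned with Pb(OAc)2 (Lindlar catalyst), quinoline, EtOAc, rt
Reagents that add atoms: none
Why: Lindlar semihydrogenation adds H2 syn and should stop at the (Z)-alkene, which brings the two tertiary carbinols within reach of one another.

Step 10
Reactants: 17 ethyl (2S)-4-[(tert-butyldimethylsilyl)oxy]-2-hydroxy-2-{(Z)-2-[(1R,2R,4aS,8aR)-1-hydroxy-2,5,5,8a-tetramethyl-4-oxodecahydronaphthalen-1-yl]ethenyl}butanoate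
Product: 20 (5S,8R,9S,10R,13S)-6-oxo-9,13-epoxylabd-11-en-16,15-olide, via desilylated diol ester 18 (not isolated), via hydroxy lactone 19 (not isolated)
Conditions: camphorsulfonic acid (0.3 equiv), CH2Cl2/MeOH (4:1), 0 °C → rt
Reagents that add atoms: none
Why: Acid removes the silyl ether, the freed γ-hydroxy ester lactonises, and the tertiary allylic C9 carbinol ionises to a cation that the C13 hydroxyl captures in a five-membered ring (cyclodehydration of a (Z)-ene-1,4-diol to a 2,5-dihydrofuran, as in spiro-ether norisoprenoid chemistry); the C13–O bond is never broken, so C13 keeps its configuration, and C9 should be set by axial attack of oxygen on the syn face, anti to the axial C1, which leaves the larger alkenyl arm equatorial.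

Step 11
Reactants: 20 (5S,8R,9S,10R,13S)-6-oxo-9,13-epoxylabd-11-en-16,15-olide
Product: 21 (5S,8R,9R,10R,13R)-6-oxo-9,13-epoxylabdan-16,15-olide
Conditions: H2 (1 atm), Rh/Al2O3 (5 %), EtOAc, rt
Reagents that add atoms: none
Why: Heterogeneous hydrogenation of the cis-disubstituted dihydrofuran double bond over rhodium, chosen over palladium to avoid hydrogenolysis of the allylic C–O bonds; no stereocentre is formed.

Step 12
Reactants: 21 (5S,8R,9R,10R,13R)-6-oxo-9,13-epoxylabdan-16,15-olide
Product: 22 (5S,6S,8R,9R,10R,13R)-6-hydroxy-9,13-epoxylabdan-16,15-olide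
Conditions: SmI2 (3 equiv), THF/MeOH, rt
Reagents that add atoms: none
Why: Single-electron reduction through the ketyl and the rapidly inverting carbinyl radical should give the thermodynamically preferred equatorial alcohol, here the syn (6S) epimer, because the axial epimer suffers a 1,3-diaxial contact with C1; the γ-lactone and the ethers should be inert to SmI2 without HMPA.

Step 13
Reactants: 22 (5S,6S,8R,9R,10R,13R)-6-hydroxy-9,13-epoxylabdan-16,15-olide
Product: 23 (5S,6S,8R,9R,10R,13R)-6-acetoxy-9,13-epoxylabdan-16,15-olide (CNP0081177.1)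
Conditions: Ac2O, pyridine, DMAP (cat.), CH2Cl2, rt
Reagents that add atoms: acetic anhydride, CC(=O)OC(C)=O
Why: DMAP-catalysed acetylation of the single, secondary hydroxyl group with retention at C6.

Compound list

1 | 2,6-dimethyl-1,4-benzoquinone | O=C1C=C(C)C(=O)C(C)=C1 | starting material
2 | 4-methylpenta-1,3-diene | C=CC=C(C)C | starting material
3 | (4aS,8aR)-2,5,5,8a-tetramethyl-4a,5,8,8a-tetrahydronaphthalene-1,4-dione (cis-fused) | O=C1C=C(C)C(=O)[C@]2(C)CC=CC(C)(C)[C@H]12 | intermediate
4 | (4R,4aS,8aR)-4-hydroxy-2,5,5,8a-tetramethyl-4a,5,8,8a-tetrahydronaphthalen-1(4H)-one (hydroxyl anti) | O[C@@H]1C=C(C)C(=O)[C@]2(C)CC=CC(C)(C)[C@H]12 | intermediate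
5 | (2R,4R,4aS,8aR)-4-hydroxy-2,5,5,8a-tetramethyloctahydronaphthalen-1(2H)-one | O[C@@H]1C[C@@H](C)C(=O)[C@]2(C)CCCC(C)(C)[C@H]12 | intermediate
6 | ethyl 1,3-dithiane-2-carboxylate | CCOC(=O)C1SCCCS1 | starting material
7 | (2-bromoethoxy)(tert-butyl)dimethylsilane | BrCCO[Si](C)(C)C(C)(C)C | starting material
8 | ethyl 2-[2-[(tert-butyldimethylsilyl)oxy]ethyl]-1,3-dithiane-2-carboxylate | CCOC(=O)C1(CCO[Si](C)(C)C(C)(C)C)SCCCS1 | intermediate
9 | ethyl 4-[(tert-butyldimethylsilyl)oxy]-2-oxobutanoate | CCOC(=O)C(=O)CCO[Si](C)(C)C(C)(C)C | intermediate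
10 | ethynyltrimethylsilane | C#C[Si](C)(C)C | starting material
11 | ethyl (2S)-4-[(tert-butyldimethylsilyl)oxy]-2-hydroxy-2-[(trimethylsilyl)ethynyl]butanoate | C[Si](C)(C)C#C[C@@](O)(CCO[Si](C)(C)C(C)(C)C)C(=O)OCC | intermediate (not isolated)
12 | ethyl (2S)-4-[(tert-butyldimethylsilyl)oxy]-2-ethynyl-2-hydroxybutanoate | C#C[C@@](O)(CCO[Si](C)(C)C(C)(C)C)C(=O)OCC | intermediate
13 | dilithio derivative of 12 (lithium acetylide, lithium alkoxide) | [Li]C#C[C@@](O[Li])(CCO[Si](C)(C)C(C)(C)C)C(=O)OCC | intermediate (not isolated)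
14 | lithium alkoxide of 5 | [Li]O[C@@H]1C[C@@H](C)C(=O)[C@]2(C)CCCC(C)(C)[C@H]12 | intermediate (not isolated)
15 | ethyl (2S)-4-[(tert-butyldimethylsilyl)oxy]-2-{[(1S,2R,4R,4aS,8aR)-1,4-dihydroxy-2,5,5,8a-tetramethyldecahydronaphthalen-1-yl]ethynyl}-2-hydroxybutanoate | O[C@@H]1C[C@@H](C)[C@@](O)(C#C[C@@](O)(CCO[Si](C)(C)C(C)(C)C)C(=O)OCC)[C@]2(C)CCCC(C)(C)[C@H]12 | intermediate
16 | ethyl (2S)-4-[(tert-butyldimethylsilyl)oxy]-2-hydroxy-2-{[(1S,2R,4aS,8aR)-1-hydroxy-2,5,5,8a-tetramethyl-4-oxodecahydronaphthalen-1-yl]ethynyl}butanoate | O=C1C[C@@H](C)[C@@](O)(C#C[C@@](O)(CCO[Si](C)(C)C(C)(C)C)C(=O)OCC)[C@]2(C)CCCC(C)(C)[C@H]12 | intermediate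
17 | ethyl (2S)-4-[(tert-butyldimethylsilyl)oxy]-2-hydroxy-2-{(Z)-2-[(1R,2R,4aS,8aR)-1-hydroxy-2,5,5,8a-tetramethyl-4-oxodecahydronaphthalen-1-yl]ethenyl}butanoate | O=C1C[C@@H](C)[C@@](O)(/C=C\[C@@](O)(CCO[Si](C)(C)C(C)(C)C)C(=O)OCC)[C@]2(C)CCCC(C)(C)[C@H]12 | intermediate
18 | ethyl (2S)-2,4-dihydroxy-2-{(Z)-2-[(1R,2R,4aS,8aR)-1-hydroxy-2,5,5,8a-tetramethyl-4-oxodecahydronaphthalen-1-yl]ethenyl}butanoate | O=C1C[C@@H](C)[C@@](O)(/C=C\[C@@](O)(CCO)C(=O)OCC)[C@]2(C)CCCC(C)(C)[C@H]12 | intermediate (not isolated)
19 | (3S)-3-hydroxy-3-{(Z)-2-[(1R,2R,4aS,8aR)-1-hydroxy-2,5,5,8a-tetramethyl-4-oxodecahydronaphthalen-1-yl]ethenyl}dihydrofuran-2(3H)-one | O=C1C[C@@H](C)[C@@](O)(/C=C\[C@@]3(O)CCOC3=O)[C@]2(C)CCCC(C)(C)[C@H]12 | intermediate (not isolated)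
20 | (5S,8R,9S,10R,13S)-6-oxo-9,13-epoxylabd-11-en-16,15-olide (spiro 2,5-dihydrofuran; ether oxygen syn at C9) | O=C1C[C@@H](C)[C@]2(C=C[C@]3(CCOC3=O)O2)[C@]2(C)CCCC(C)(C)[C@H]12 | intermediate
21 | (5S,8R,9R,10R,13R)-6-oxo-9,13-epoxylabdan-16,15-olide | O=C1C[C@@H](C)[C@]2(CC[C@]3(CCOC3=O)O2)[C@]2(C)CCCC(C)(C)[C@H]12 | intermediate
22 | (5S,6S,8R,9R,10R,13R)-6-hydroxy-9,13-epoxylabdan-16,15-olide (hydroxyl syn) | O[C@H]1C[C@@H](C)[C@]2(CC[C@]3(CCOC3=O)O2)[C@]2(C)CCCC(C)(C)[C@H]12 | intermediate
23 | (5S,6S,8R,9R,10R,13R)-6-acetoxy-9,13-epoxylabdan-16,15-olide (CNP0081177.1) | CC(=O)O[C@H]1C[C@@H](C)[C@]2(CC[C@]3(CCOC3=O)O2)[C@]2(C)CCCC(C)(C)[C@H]12 | target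

Total step count: 13. Longest linear sequence: 10 steps (steps 1–3 then 7–13; the side-chain branch, steps 4–6 then 7–13, is equally long).

Steps most likely to fail

Step 1. The diene, whose cis-methyl group disfavours the s-cis conformation, may react with the activated quinone stepwise, through a zwitterion that collapses to [2+2] or O-alkylated products or loses a proton; an ion-pair pathway would also erode face selectivity. The fallback sets out from 1 and keeps the catalysed cycloaddition but uses a diene without a cis-methyl group, allylidenecyclopropane F1 (from acrolein and cyclopropylidenetriphenylphosphorane by Wittig olefination), a known gem-dimethyl equivalent. The spiro-cyclopropane adduct F2 would be reduced under the conditions of step 2 to the allylic alcohol F3 and hydrogenated under the conditions of step 3 to the saturated hydroxy ketone F4. Hydrogenolysis of the unsubstituted CH2–CH2 bond of the three-membered ring (H2, PtO2, AcOH) would then unveil the gem-dimethyl group, and the route is rejoined at 5.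

Step 10. The allylic C9 cation may lose the C8 proton to give a diene (which would scramble C8), be intercepted by methanol with allylic transposition, or be captured on the anti face and give the C9 epimer. The fallback sets out from 16 and closes the ether without an allylic cation. Complete hydrogenation of the alkyne (H2, Pd/C, EtOAc) would give the saturated diol ester F5. Bu4NF would remove the silyl group, and the freed γ-hydroxy ester would lactonise to the hydroxy lactone F6. Cyclodehydration of this ditertiary 1,4-diol (TsOH, CH2Cl2, or BF3·OEt2 at low temperature) passes through a localised chair C9 cation that cannot transpose and should be attacked axially. This comes back to the route at 21 and makes step 11 unnecessary.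

Step 12. The electron-transfer reduction may not reach thermodynamic control (kinetic protonation would give the axial alcohol), and reductive cleavage of the C13–O bond α to the lactone carbonyl may compete. The fallback sets out from 21 and replaces thermodynamic control by kinetic reduction followed by inversion. LiBH(s-Bu)3 at −78 °C attacks equatorially and should give the axial C6 epimer F7 cleanly. Mitsunobu reaction with acetic acid (PPh3, diisopropyl azodicarboxylate, THF) would then install the acetate with inversion, which comes back to the route at 23 and makes step 13 unnecessary.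

Further compounds

F1 | step 1 | allylidenecyclopropane (prop-2-en-1-ylidenecyclopropane) | C=CC=C1CC1
F2 | step 1 | cis-fused spiro-cyclopropane adduct, the analogue of 3 with a spiro-cyclopropane at C4 in place of the gem-dimethyl group | O=C1C=C(C)C(=O)[C@]2(C)CC=CC3(CC3)[C@H]12
F3 | step 1 | allylic alcohol, the analogue of 4 with a spiro-cyclopropane at C4 | O[C@@H]1C=C(C)C(=O)[C@]2(C)CC=CC3(CC3)[C@H]12
F4 | step 1 | saturated hydroxy ketone, the analogue of 5 with a spiro-cyclopropane at C4 | O[C@@H]1C[C@@H](C)C(=O)[C@]2(C)CCCC3(CC3)[C@H]12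
F5 | step 10 | saturated diol ester, the 11,12-dihydro derivative of 17 | O=C1C[C@@H](C)[C@@](O)(CC[C@@](O)(CCO[Si](C)(C)C(C)(C)C)C(=O)OCC)[C@]2(C)CCCC(C)(C)[C@H]12
F6 | step 10 | saturated hydroxy lactone, the 11,12-dihydro derivative of 19 | O=C1C[C@@H](C)[C@@](O)(CC[C@@]3(O)CCOC3=O)[C@]2(C)CCCC(C)(C)[C@H]12
F7 | step 12 | (5S,6R,8R,9R,10R,13R)-6-hydroxy-9,13-epoxylabdan-16,15-olide, the C6 epimer of 22 (hydroxyl anti, axial) | O[C@@H]1C[C@@H](C)[C@]2(CC[C@]3(CCOC3=O)O2)[C@]2(C)CCCC(C)(C)[C@H]12
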